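**Strategy**

The cyclohexane ring is cut at C1–C2 and C5–C6 into isoprene and a 1,1-disubstituted alkenyl boronate whose boron stands for the tertiary hydroxyl. One Diels–Alder reaction thus joins the ring to the quaternary cyclopentane carbon and sets the carbinol centre C1. It exploits the 1,4-relationship of carbinol C1 and methyl-bearing C4 in the cyclohexane ring (para orientation of isoprene) and the carbonyl next to the quaternary carbon of the cyclopentenone precursor, made from camphoric anhydride, which holds boron syn and exposes one face. An oxygen bridge from C1 to C4 then relays this centre to the trans Br/Cl pair; cyclopentane Br and OH come last.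

Key step: step 8

Remark: anhydride 1 is taken as commercial; it is otherwise one step from (1R,3S)-camphoric acid with acetic anhydride.

**Route**

Step 1
Reactants: 1 (1R,5S)-1,8,8-trimethyl-3-oxabicyclo[3.2.1]octane-2,4-dione
Product: 2 (1R,5S)-1,8,8-trimethyl-3-oxabicyclo[3.2.1]octan-2-one
Conditions: NaBH4, THF, 0 °C to rt; then 2 M HCl
Reagents that add atoms: none
Why: Reduction of a cyclic anhydride to a lactone by NaBH4: hydride attacks the less hindered carbonyl on the CH carbon and the hydroxy acid lactonises on acidification, so the neopentyl carbonyl survives as the lactone and no stereocenter is touched.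

Step 2
Reactants: 2 (1R,5S)-1,8,8-trimethyl-3-oxabicyclo[3.2.1]octan-2-one
Product: 3 1-[(1R,3S)-3-(hydroxymethyl)-1,2,2-trimethylcyclopentyl]ethan-1-one
Conditions: MeLi (1.1 equiv), Et2O, −78 °C; aq. NH4Cl
Reagents that add atoms: methyllithium, [Li]C
Why: Nucleophilic addition of methyllithium to a lactone that has no α-hydrogen and a neopentyl carbonyl stops at the lithium hemiketal, which collapses to the methyl ketone and primary alcohol on work-up; both stereocenters are untouched.

Step 3
Reactants: 3 1-[(1R,3S)-3-(hydroxymethyl)-1,2,2-trimethylcyclopentyl]ethan-1-one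
Product: 4 (1S,3R)-3-acetyl-2,2,3-trimethylcyclopentane-1-carboxylic acid
Conditions: TEMPO (cat.), PhI(OAc)2, MeCN/H2O, rt
Reagents that add atoms: water, O
Why: TEMPO-catalysed oxidation of the primary alcohol with PhI(OAc)2 runs through the aldehyde hydrate to the carboxylic acid and leaves the ketone and both stereocenters alone.

Step 4
Reactants: 4 (1S,3R)-3-acetyl-2,2,3-trimethylcyclopentane-1-carboxylic acid
Product: 5 1-[(1R)-1,2,2-trimethylcyclopent-3-en-1-yl]ethan-1-one
Conditions: Pb(OAc)4, Cu(OAc)2 (cat.), pyridine, benzene, 80 °C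
Reagents that add atoms: none
Why: Kochi oxidative decarboxylation: the secondary alkyl radical formed from the lead carboxylate is oxidised by divalent copper and loses the only β-hydrogen available, from the ring CH2 (the other neighbour is quaternary), so the alkene forms regioselectively while the quaternary stereocenter is retained.

Step 5
Reactants: 5 1-[(1R)-1,2,2-trimethylcyclopent-3-en-1-yl]ethan-1-one
Product: 6 (5R)-5-acetyl-4,4,5-trimethylcyclopent-2-en-1-one
Conditions: Rh2(cap)4 (cat., cap = caprolactamate), t-BuOOH, K2CO3 (cat.), CH2Cl2, rt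
Reagents that add atoms: tert-butyl hydroperoxide, CC(C)(C)OO
Why: Allylic C–H oxidation with t-BuOOH under Rh2(cap)4 catalysis converts the only allylic CH2 into the ketone (the other allylic carbon is quaternary and the allyl radical is trapped at its less hindered end), giving the cyclopentenone without touching the stereocenter.

Step 6
Reactants: 6 (5R)-5-acetyl-4,4,5-trimethylcyclopent-2-en-1-one
Product: 7 1-[(1R)-1,5,5-trimethyl-2-oxocyclopent-3-en-1-yl]ethenyl trifluoromethanesulfonate
Conditions: KN(SiMe3)2, THF, −78 °C; PhNTf2; aq. NH4Cl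
Reagents that add atoms: N-phenylbis(trifluoromethanesulfonimide), O=S(=O)(N(c1ccccc1)S(=O)(=O)C(F)(F)F)C(F)(F)F
Why: Kinetic deprotonation of the acetyl CH3, the only enolisable position, and O-sulfonylation of the enolate with PhNTf2 gives the alkenyl triflate (enol triflate formation).

Step 7
Reactants: 7 1-[(1R)-1,5,5-trimethyl-2-oxocyclopent-3-en-1-yl]ethenyl trifluoromethanesulfonate
Product: 8 (5S)-4,4,5-trimethyl-5-[1-(4,4,5,5-tetramethyl-1,3,2-dioxaborolan-2-yl)ethenyl]cyclopent-2-en-1-one
Conditions: B2pin2, PdCl2(PPh3)2 (cat.), PPh3, KOPh, toluene, 50 °C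
Reagents that add atoms: bis(pinacolato)diboron, CC1(C)OB(OC1(C)C)B1OC(C)(C)C(C)(C)O1
Why: Miyaura borylation: oxidative addition of the alkenyl triflate to zerovalent palladium, transmetalation with B2pin2 activated by phenoxide and reductive elimination give the alkenyl boronate with the double bond in place (the descriptor changes only through priorities).

Step 8
Reactants: 8 (5S)-4,4,5-trimethyl-5-[1-(4,4,5,5-tetramethyl-1,3,2-dioxaborolan-2-yl)ethenyl]cyclopent-2-en-1-one; 9 isoprene
Product: 11 (5R)-5-[(1R)-1-hydroxy-4-methylcyclohex-3-en-1-yl]-4,4,5-trimethylcyclopent-2-en-1-one, via cyclohexenyl pinacol boronate 10 (not isolated)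
Conditions: 9 (excess), BHT (cat.), toluene, 150 °C, sealed tube; then H2O2, pH 7 phosphate buffer, THF, 0 °C to rt
Reagents that add atoms: hydrogen peroxide, OO
Why: Thermal, concerted but asynchronous [4+2] cycloaddition in which isoprene adds across the CH2=C(B) unit of 8, the boron p-orbital acting as the acceptor as in the known Diels–Alder reactions of alkenylboron dienophiles, which is the closest known reaction type. The cyclohexene ring is closed by suprafacial intermolecular cycloaddition, the CH2–CH2 bond and the C(B)–CH2 bond forming in the same step. The new quaternary stereocenter is controlled by the adjacent quaternary ring carbon: the flat ring carbonyl sits syn to boron (B···O contact and least strain beside the boronate), C(CH3)2 is then perpendicular to the alkene, and the diene adds to the opposite face, next to the ring methyl. The step needs para regioselectivity (methyl 1,4 to boron), secured because C1 of isoprene, with the larger HOMO coefficient, bonds to the unsubstituted CH2 terminus while its methyl stays away from the crowded boron-bearing carbon. Chemoselectivity over the ring enone rests on the neopentyl β-carbon of that enone, and the endo/exo question creates no stereoisomers. Buffered peroxide then oxidises the tertiary C–B bond with retention, turning the boron-bearing carbon into the carbinol carbon without base-induced retro-aldol cleavage.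

Step 9
Reactants: 11 (5R)-5-[(1R)-1-hydroxy-4-methylcyclohex-3-en-1-yl]-4,4,5-trimethylcyclopent-2-en-1-one
Product: 12 (5R)-5-[(1R,3S,4S)-3-bromo-4-methyl-7-oxabicyclo[2.2.1]heptan-1-yl]-4,4,5-trimethylcyclopent-2-en-1-one
Conditions: NBS, CH2Cl2, 0 °C, dark
Reagents that add atoms: N-bromosuccinimide, O=C1CCC(=O)N1Br
Why: Bromoetherification (5-exo, Markovnikov): only the bromonium ion on the face opposite to the tertiary hydroxyl can be opened intramolecularly at the methyl-bearing carbon, so the new C–O bond is cis to the carbinol oxygen and bromine ends up anti to the oxygen bridge (endo), both centres following from the carbinol configuration; the bridge also masks the retro-aldol-prone β-hydroxy ketone.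

Step 10
Reactants: 12 (5R)-5-[(1R,3S,4S)-3-bromo-4-methyl-7-oxabicyclo[2.2.1]heptan-1-yl]-4,4,5-trimethylcyclopent-2-en-1-one
Product: 13 (2R,4R)-2-[(1R,3S,4S)-3-bromo-4-methyl-7-oxabicyclo[2.2.1]heptan-1-yl]-2,3,3-trimethyl-4-(4,4,5,5-tetramethyl-1,3,2-dioxaborolan-2-yl)cyclopentan-1-one
Conditions: B2pin2, CuCl (cat.), Xantphos (cat.), NaOt-Bu (cat.), MeOH, THF, rt
Reagents that add atoms: bis(pinacolato)diboron, CC1(C)OB(OC1(C)C)B1OC(C)(C)C(C)(C)O1
Why: Copper-catalysed conjugate borylation of the enone: the boryl copper species adds to the β-carbon from the face of the ring methyl, anti to the bulky bicyclic substituent on the quaternary carbon, so the boronate is trans to that substituent; the catalytic alkoxide leaves the alkyl bromide alone.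

Step 11
Reactants: 13 (2R,4R)-2-[(1R,3S,4S)-3-bromo-4-methyl-7-oxabicyclo[2.2.1]heptan-1-yl]-2,3,3-trimethyl-4-(4,4,5,5-tetramethyl-1,3,2-dioxaborolan-2-yl)cyclopentan-1-one
Product: 14 (1R,2S,4R)-2-[(1R,3S,4S)-3-bromo-4-methyl-7-oxabicyclo[2.2.1]heptan-1-yl]-2,3,3-trimethyl-4-(4,4,5,5-tetramethyl-1,3,2-dioxaborolan-2-yl)cyclopentan-1-ol
Conditions: NaBH4, MeOH, −40 °C
Reagents that add atoms: none
Why: Hydride reduction of the ketone with NaBH4: hydride approaches from the face of the α-methyl group, away from the quaternary bicyclic substituent, which places the new hydroxyl cis to that substituent.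

Step 12
Reactants: 14 (1R,2S,4R)-2-[(1R,3S,4S)-3-bromo-4-methyl-7-oxabicyclo[2.2.1]heptan-1-yl]-2,3,3-trimethyl-4-(4,4,5,5-tetramethyl-1,3,2-dioxaborolan-2-yl)cyclopentan-1-ol
Product: 16 (1R,2S,4S)-4-bromo-2-[(1R,3S,4S)-3-bromo-4-methyl-7-oxabicyclo[2.2.1]heptan-1-yl]-2,3,3-trimethylcyclopentan-1-ol, via dilithium aryl boronate complex 15 (not isolated)
Conditions: 3,5-(CF3)2C6H3Br, n-BuLi, THF, −78 °C; add 14; then NBS, −78 °C to rt; aq. NH4Cl
Reagents that add atoms: N-bromosuccinimide, O=C1CCC(=O)N1Br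
Why: Stereospecific bromodeboronation of a secondary boronic ester: the electron-rich aryl boronate complex is attacked by NBS at carbon with inversion (SE2), which turns the boronate trans to the bicyclic substituent into the bromide cis to it and cis to the hydroxyl.

Step 13
Reactants: 16 (1R,2S,4S)-4-bromo-2-[(1R,3S,4S)-3-bromo-4-methyl-7-oxabicyclo[2.2.1]heptan-1-yl]-2,3,3-trimethylcyclopentan-1-ol
Product: 17 (1R,2S,4S)-4-bromo-2-[(1R,3S,4S)-3-bromo-4-chloro-1-hydroxy-4-methylcyclohexyl]-2,3,3-trimethylcyclopentan-1-ol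
Conditions: BCl3 (2.2 equiv), CH2Cl2, −78 to −30 °C; aq. NaHCO3
Reagents that add atoms: boron trichloride, ClB(Cl)Cl
Why: Lewis acid cleavage of the tertiary bridging ether by BCl3: the antiperiplanar endo bromine assists ionisation of the O–C(CH3) bond as a bromonium ion, which chloride opens at the tertiary carbon from the face the oxygen has left, so chlorine replaces oxygen with retention (double inversion) and aqueous work-up frees both hydroxyls.

**Compound list**

1 | (1R,5S)-1,8,8-trimethyl-3-oxabicyclo[3.2.1]octane-2,4-dione ((1R,3S)-camphoric anhydride) | CC1(C)[C@@H]2CC[C@@]1(C)C(=O)OC2=O | starting material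
2 | (1R,5S)-1,8,8-trimethyl-3-oxabicyclo[3.2.1]octan-2-one (lactone carbonyl on the methyl-bearing bridgehead) | CC1(C)[C@@H]2CC[C@@]1(C)C(=O)OC2 | intermediate
3 | 1-[(1R,3S)-3-(hydroxymethyl)-1,2,2-trimethylcyclopentyl]ethan-1-one (acetyl and CH2OH cis) | CC1(C)[C@@H](CO)CC[C@@]1(C)C(C)=O | intermediate
4 | (1S,3R)-3-acetyl-2,2,3-trimethylcyclopentane-1-carboxylic acid | CC1(C)[C@@H](C(=O)O)CC[C@@]1(C)C(C)=O | intermediate
5 | 1-[(1R)-1,2,2-trimethylcyclopent-3-en-1-yl]ethan-1-one | CC1(C)C=CC[C@@]1(C)C(C)=O | intermediate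
6 | (5R)-5-acetyl-4,4,5-trimethylcyclopent-2-en-1-one | CC1(C)C=CC(=O)[C@@]1(C)C(C)=O | intermediate
7 | 1-[(1R)-1,5,5-trimethyl-2-oxocyclopent-3-en-1-yl]ethenyl trifluoromethanesulfonate | CC1(C)C=CC(=O)[C@@]1(C)C(=C)OS(=O)(=O)C(F)(F)F | intermediate
8 | (5S)-4,4,5-trimethyl-5-[1-(4,4,5,5-tetramethyl-1,3,2-dioxaborolan-2-yl)ethenyl]cyclopent-2-en-1-one | CC1(C)C=CC(=O)[C@@]1(C)C(=C)B2OC(C)(C)C(C)(C)O2 | intermediate
9 | isoprene (2-methylbuta-1,3-diene) | C=CC(C)=C | starting material
10 | (5S)-4,4,5-trimethyl-5-[(1S)-4-methyl-1-(4,4,5,5-tetramethyl-1,3,2-dioxaborolan-2-yl)cyclohex-3-en-1-yl]cyclopent-2-en-1-one | CC1(C)C=CC(=O)[C@@]1(C)[C@@]1(B2OC(C)(C)C(C)(C)O2)CCC(C)=CC1 | intermediate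
11 | (5R)-5-[(1R)-1-hydroxy-4-methylcyclohex-3-en-1-yl]-4,4,5-trimethylcyclopent-2-en-1-one | CC1(C)C=CC(=O)[C@@]1(C)[C@@]1(O)CCC(C)=CC1 | intermediate
12 | (5R)-5-[(1R,3S,4S)-3-bromo-4-methyl-7-oxabicyclo[2.2.1]heptan-1-yl]-4,4,5-trimethylcyclopent-2-en-1-one (Br endo, anti to the oxygen bridge) | CC1(C)C=CC(=O)[C@@]1(C)[C@]12CC[C@](C)(O1)[C@@H](Br)C2 | intermediate
13 | (2R,4R)-2-[(1R,3S,4S)-3-bromo-4-methyl-7-oxabicyclo[2.2.1]heptan-1-yl]-2,3,3-trimethyl-4-(4,4,5,5-tetramethyl-1,3,2-dioxaborolan-2-yl)cyclopentan-1-one (boron trans to the bicyclic group) | CC1(C)[C@H](B2OC(C)(C)C(C)(C)O2)CC(=O)[C@@]1(C)[C@]12CC[C@](C)(O1)[C@@H](Br)C2 | intermediate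
14 | (1R,2S,4R)-2-[(1R,3S,4S)-3-bromo-4-methyl-7-oxabicyclo[2.2.1]heptan-1-yl]-2,3,3-trimethyl-4-(4,4,5,5-tetramethyl-1,3,2-dioxaborolan-2-yl)cyclopentan-1-ol (OH cis, boron trans to the bicyclic group) | CC1(C)[C@H](B2OC(C)(C)C(C)(C)O2)C[C@@H](O)[C@@]1(C)[C@]12CC[C@](C)(O1)[C@@H](Br)C2 | intermediate
15 | dilithium salt of 14 as its B-[3,5-bis(trifluoromethyl)phenyl] boronate complex (lithium alkoxide, lithium borate) | [Li+].[Li+].CC1(C)[C@H]([B-]2(OC(C)(C)C(C)(C)O2)c3cc(cc(c3)C(F)(F)F)C(F)(F)F)C[C@@H]([O-])[C@@]1(C)[C@]12CC[C@](C)(O1)[C@@H](Br)C2 | intermediate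
16 | (1R,2S,4S)-4-bromo-2-[(1R,3S,4S)-3-bromo-4-methyl-7-oxabicyclo[2.2.1]heptan-1-yl]-2,3,3-trimethylcyclopentan-1-ol | CC1(C)[C@@H](Br)C[C@@H](O)[C@@]1(C)[C@]12CC[C@](C)(O1)[C@@H](Br)C2 | intermediate
17 | (1R,2S,4S)-4-bromo-2-[(1R,3S,4S)-3-bromo-4-chloro-1-hydroxy-4-methylcyclohexyl]-2,3,3-trimethylcyclopentan-1-ol | CC1(C)[C@@H](Br)C[C@@H](O)[C@@]1(C)[C@@]1(O)CC[C@](C)(Cl)[C@@H](Br)C1 | target

**Count and risks**

Total step count: 13. Longest linear sequence: 13 steps (1 to 17; isoprene 9 enters at step 8).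

Step 8. The cycloaddition may stall, because a weakly activated dienophile has to form a quaternary carbon next to a quaternary carbon, or it may lose facial or para selectivity. Fallback, with an acetyl group instead of boron as the hydroxyl surrogate: from 7, carbonylative Stille coupling (CO, Me4Sn, Pd(PPh3)4, LiCl, THF) should give the enone (5R)-4,4,5-trimethyl-5-(3-oxobut-1-en-2-yl)cyclopent-2-en-1-one F1. A Me2AlCl-promoted Diels–Alder reaction of F1 with 9 should give the methyl ketone 5-(1-acetyl-4-methylcyclohex-3-en-1-yl)-4,4,5-trimethylcyclopent-2-en-1-one F2. Baeyer–Villiger oxidation with Me3SiOOSiMe3 and Me3SiOTf, which spares C=C bonds, should let the quaternary carbon migrate with retention to the tertiary acetate (1R)-4-methyl-1-[(1R)-1,5,5-trimethyl-2-oxocyclopent-3-en-1-yl]cyclohex-3-en-1-yl acetate F3. i-Bu2AlH then removes the acetate and reduces the enone to the diol 5-[(1R)-1-hydroxy-4-methylcyclohex-3-en-1-yl]-4,4,5-trimethylcyclopent-2-en-1-ol F4, and MnO2 re-oxidises the allylic alcohol, which returns to 11.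

Step 13. Ionisation may take place at the other tertiary C–O bond, chloride may open the bromonium ion at the secondary carbon, or the freed alkoxide may close the bridge again. Fallback, by acylative ether cleavage: from 16, AcCl with ZnCl2 in CH2Cl2 should cleave the bridge to the chloro diacetate (1R,2S,4S)-2-[(1R,3S,4S)-1-acetoxy-3-bromo-4-chloro-4-methylcyclohexyl]-4-bromo-2,3,3-trimethylcyclopentyl acetate F5, in which the tertiary oxygen is held as an ester and cannot re-close; K2CO3 in MeOH then gives 17.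

Step 12. The boronate complex may fail to form at the neopentyl-type carbon, or it may react with NBS by electron transfer and lose stereospecificity. Fallback, by hydrogen-atom transfer to a vinyl bromide instead of substitution at boron: from 13, NaBO3 oxidation (retention) should give the β-hydroxy ketone 2-[(1R,3S,4S)-3-bromo-4-methyl-7-oxabicyclo[2.2.1]heptan-1-yl]-4-hydroxy-2,3,3-trimethylcyclopentan-1-one F6. Periodinane oxidation (DMP) gives the diketone 4-[(1R,3S,4S)-3-bromo-4-methyl-7-oxabicyclo[2.2.1]heptan-1-yl]-4,5,5-trimethylcyclopentane-1,3-dione F7. (COBr)2 with catalytic DMF gives, at the less hindered carbonyl next to C(CH3)2, the bromo enone 3-bromo-5-[(1R,3S,4S)-3-bromo-4-methyl-7-oxabicyclo[2.2.1]heptan-1-yl]-4,4,5-trimethylcyclopent-2-en-1-one F8. Luche reduction (NaBH4, CeCl3) gives the allylic alcohol 3-bromo-5-[(1R,3S,4S)-3-bromo-4-methyl-7-oxabicyclo[2.2.1]heptan-1-yl]-4,4,5-trimethylcyclopent-2-en-1-ol F9 with the hydroxyl cis to the bicyclic group. Hydrogenation by hydrogen-atom transfer (Mn(dpm)3, PhSiH3, t-BuOOH, i-PrOH) then delivers hydrogen to the bromine-bearing carbon from the methyl face and returns to 16.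

Further compounds
F1 | step 8 | (5R)-4,4,5-trimethyl-5-(3-oxobut-1-en-2-yl)cyclopent-2-en-1-one | CC1(C)C=CC(=O)[C@@]1(C)C(=C)C(C)=O
F2 | step 8 | 5-(1-acetyl-4-methylcyclohex-3-en-1-yl)-4,4,5-trimethylcyclopent-2-en-1-one (acetyl in the place of the hydroxyl of 11) | CC1(C)C=CC(=O)[C@@]1(C)[C@@]1(C(C)=O)CCC(C)=CC1
F3 | step 8 | (1R)-4-methyl-1-[(1R)-1,5,5-trimethyl-2-oxocyclopent-3-en-1-yl]cyclohex-3-en-1-yl acetate | CC1(C)C=CC(=O)[C@@]1(C)[C@@]1(OC(C)=O)CCC(C)=CC1
F4 | step 8 | 5-[(1R)-1-hydroxy-4-methylcyclohex-3-en-1-yl]-4,4,5-trimethylcyclopent-2-en-1-ol (both epimers at the ring carbinol) | CC1(C)C=CC(O)[C@@]1(C)[C@@]1(O)CCC(C)=CC1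
F5 | step 13 | (1R,2S,4S)-2-[(1R,3S,4S)-1-acetoxy-3-bromo-4-chloro-4-methylcyclohexyl]-4-bromo-2,3,3-trimethylcyclopentyl acetate | CC1(C)[C@@H](Br)C[C@@H](OC(C)=O)[C@@]1(C)[C@@]1(OC(C)=O)CC[C@](C)(Cl)[C@@H](Br)C1
F6 | step 12 | 2-[(1R,3S,4S)-3-bromo-4-methyl-7-oxabicyclo[2.2.1]heptan-1-yl]-4-hydroxy-2,3,3-trimethylcyclopentan-1-one (hydroxyl trans to the bicyclic group) | CC1(C)[C@H](O)CC(=O)[C@@]1(C)[C@]12CC[C@](C)(O1)[C@@H](Br)C2
F7 | step 12 | 4-[(1R,3S,4S)-3-bromo-4-methyl-7-oxabicyclo[2.2.1]heptan-1-yl]-4,5,5-trimethylcyclopentane-1,3-dione | CC1(C)C(=O)CC(=O)[C@@]1(C)[C@]12CC[C@](C)(O1)[C@@H](Br)C2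
F8 | step 12 | 3-bromo-5-[(1R,3S,4S)-3-bromo-4-methyl-7-oxabicyclo[2.2.1]heptan-1-yl]-4,4,5-trimethylcyclopent-2-en-1-one | CC1(C)C(Br)=CC(=O)[C@@]1(C)[C@]12CC[C@](C)(O1)[C@@H](Br)C2
F9 | step 12 | 3-bromo-5-[(1R,3S,4S)-3-bromo-4-methyl-7-oxabicyclo[2.2.1]heptan-1-yl]-4,4,5-trimethylcyclopent-2-en-1-ol (hydroxyl cis to the bicyclic group) | CC1(C)C(Br)=C[C@@H](O)[C@@]1(C)[C@]12CC[C@](C)(O1)[C@@H](Br)C2
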